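## Analysis of the target

- Target 37 (C42H30O23) is a linear phlorotannin of the fuhalol type. Seven benzene rings, lettered A to G from the 2,4,6-trihydroxyphenoxy end to the 3,4,5-trihydroxyphenoxy end, are joined only by six diaryl ether oxygens and carry seventeen free hydroxyls.
- In every ring, C1 is the carbon whose oxygen points towards ring A; in ring A it is the ether carbon itself.
- Rings B, D and F share one pattern: aryloxy at C1 and C4, hydroxyl at C3 and C5. Each therefore has a C4 ether oxygen wedged between two oxygenated carbons. Rings C and E carry their two ether oxygens on the neighbouring carbons C1 and C6, and ring C is oxygenated at five of its six positions.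
- There is no stereocenter and no configurationally stable axis, so the whole problem is one of constitution: which oxygen sits on which carbon.
- The pyrogallol arrays of rings C and G and the other polyhydroxy arrays oxidise in air, fastest as phenolates. The free polyphenol should therefore appear only in the last step and should never meet base.
- The difficulty lies in six C–O bonds between electron-rich, ortho-crowded arenes. Copper etherification copes with this for small partners, but it would be at its weakest in a union of two trimers at a flanked carbon.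
- The strategy rests on ring D, which has para ether oxygens at C1 and C4, hydroxyls at C3 and C5, and hydrogens at C2 and C6. This is the pattern produced when a 3-alkoxy-4-aryloxycyclobutenone and an aryl ethynyl ether merge by benzannulation. Ring D can therefore be grown between the two halves with both of its ether oxygens already in place.

## Retrosynthetic reasoning

**37 ⇒ 36.** The last operation has to release all the phenols at once. Fifteen O–CH3 bonds and one O–CH2CH3 bond of 36 are cut by Lewis-acid ether cleavage, and the diaryl ether C–O bonds are inert to it. Methyl ethers are chosen because every ring is sold in that form. They also survive alkyllithium, peracid, hot copper/base mixtures and the thermolysis that come before.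

**36 ⇒ 16 + 31.** Ring D is taken apart at D C3–C2 and D C1–C6.
- D C2 and D C1 become the two alkyne carbons of ethynyl ether 16.
- D C3, C4, C5 and C6 become the four ring carbons of cyclobutenone 31.
- Cutting inside the ring rather than at one of its oxygens avoids any arene–oxygen coupling between two trimers, and it divides the molecule into near-equal halves.
- The forward reaction has to open 31, capture the vinylketene with 16 in one orientation only, and aromatise.

**31 ⇒ 27 + 28, and 27 ⇒ 25.** The cyclobutenone is cut at C1–C2 and C3–C4 into aryloxyketene 30 and ethoxyacetylene 28. The ketene comes from aryloxyacetic acid 27. The flanked D C4–O bond is thus traced back to a plain O-alkylation of phenol 25 with a two-carbon acetate unit. This is an sp3 substitution that does not feel the crowding an aryl–oxygen coupling would.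

**16 ⇒ 13 ⇒ 10 + 11.** The D C1–O bond is traced back to the addition of the phenoxide of 10 to the two-carbon unit of trichloroethylene 11, giving dichlorovinyl ether 13. An alkyllithium then strips 13 to the alkyne. The electrophile is small and linear, so the doubly flanked hydroxyl at ring C C6 is no obstacle.

**25 ⇒ 23 ⇒ 21 + 22.** The E C6–O bond is cut. Ring E enters as bromo aldehyde 22.
- Its formyl group sits on the future E C1 and serves twice: it activates the neighbouring bromide for copper catalysis, and it is later converted to the E C1 hydroxyl by Baeyer–Villiger oxidation.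
- The nucleophile 21 is an unhindered, electron-rich phenol.

**21 ⇒ 19 ⇒ 17 + 18.** The F C4–O bond is cut with the same logic. Phenol 17 (ring G) attacks bromide 18 (ring F), which is activated by its para formyl group, and that formyl group becomes the F C1 hydroxyl. The opposite polarity would need a phenoxide conjugated to a para formyl group, which is a poor nucleophile for copper.

**10 ⇒ 8 ⇒ 5 + 7, and 7 ⇒ 6.** The bond from the B C4 oxygen to C C1 is cut.
- Ring C enters as bromo aldehyde 7, whose bromide has one ortho hydrogen and one ortho formyl group. The hindered but electron-rich phenol 5 can therefore reach it.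
- The formyl carbon marks C C6, the site of the later ynol ether.
- Aldehyde 7 comes from the symmetric bromide 6 by formylation at either of its two equivalent free positions.

**5 ⇒ 4 ⇒ 2 + 3, and 2 ⇒ 1.** The O–B C1 bond is cut so that the crowding lies on the nucleophile 3, while the bromide carbon of 2 has two ortho hydrogens. The B C4 hydroxyl of 1 has to be masked as a benzyl ether during this coupling; otherwise 1 would couple with itself.

## Alternatives that were turned down

**Alternative 1:**
- *Disconnection.* Both ether bonds of ring B, O–B C1 and B C4–O, are cut at once, so ring B becomes a doubly electrophilic linchpin between rings A and C.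
- *Forward key step.* The cationic cyclopentadienylruthenium hexafluorophosphate complex of 2,5-dichloro-1,3-dimethoxybenzene A2 is treated in one flask with two phenoxides in turn. The phenoxide of 3 takes the open C1 chloride. The phenoxide of 2-(benzyloxy)-3,4,5-trimethoxyphenol A3 then takes the flanked C4 chloride, giving the complexed trimer A1. Photochemical release of the arene and hydrogenolysis would lead to 10.
- *In its favour.* Coordination to divalent ruthenium turns an electron-rich dimethoxyarene into a good SNAr substrate near room temperature, and three rings are joined in one operation. On temperature, on the number of operations for the A–B–C half, and on forming the flanked B C4–O bond without copper, it is stronger than steps 1 to 6 of the chosen route.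
- *Against it.*
  - The order of the two substitutions rests only on a steric difference between the chlorides.
  - The first aryloxy group makes the ring less electrophilic just when the more hindered chloride must be displaced by an ortho-disubstituted phenoxide.
  - A full equivalent of ruthenium, a complexation step and a decomplexation step are spent per linchpin.
  - A3 is not purchasable.
  - Above all, it serves one half and not the junction. The union at ring D would be the same substitution with two trimeric phenoxides as nucleophiles.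
- *Comparison.* The chosen strategy accepts slower copper chemistry on small pieces. In exchange it offers a junction that needs no aryl–oxygen bond formation at all.

**Alternative 2:**
- *Disconnection.* Ring C is built de novo, and the bond cut in the key step is C C2–C3.
- *Forward key step.* 4-{1-[4-(Benzyloxy)-2,6-dimethoxyphenoxy]vinyl}-4-hydroxy-2,3-dimethoxycyclobut-2-enone A5 is made by adding a 1-aryloxyvinyl anion to a squarate ester. On heating it opens to a dienylketene, and the vinyl terminus closes onto the ketene carbon. The product is the hydroquinone 5-[4-(benzyloxy)-2,6-dimethoxyphenoxy]-2,3-dimethoxybenzene-1,4-diol A4 (a Moore-type ring expansion).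
- *In its favour.* It places five oxygens on ring C with full regiocontrol. All bond formation after the ring opening is intramolecular, so the step itself is more secure than a bimolecular capture of a vinylketene. On that point it is stronger than the chosen key step.
- *Against it.*
  - A4 has two free hydroxyls, and the one needed for ring D (C C6, between aryloxy and methoxy) is the more hindered. The other must therefore be capped selectively first.
  - The hydroquinone oxidises easily to the quinone.
  - The vinyl anion requires α-metalation of an enol ether next to a ring with three ortho-directing oxygens.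
  - The ring construction is spent on a ring whose pattern is available in one step from a purchased arene (6 to 7). It brings no convergence, and the junction at ring D stays unsolved.
- *Comparison.* The chosen strategy uses closely related electrocyclic chemistry, but at the one ring where it also joins the two halves.

**Alternative 3:**
- *Disconnection.* The two neighbouring bonds E C1–O and E C6–O are cut, which leaves ring E as an aryne.
- *Forward key step.* Halogen–magnesium exchange on 2-iodo-3,5-dimethoxyphenyl 4-chlorobenzenesulfonate A7 releases 3,5-dimethoxybenzyne. The magnesium phenolate of 4-(benzyloxy)-2,6-dimethoxyphenol A8 adds at E C1, which puts the carbanion at E C6 next to the inductively withdrawing methoxy group. Trapping with a borate ester and oxidative work-up gives 2-[4-(benzyloxy)-2,6-dimethoxyphenoxy]-4,6-dimethoxyphenol A6.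
- *In its favour.* Both vicinal oxygens of ring E enter in one flask, the methoxy group steers the regiochemistry, and the flanked D C4–O bond forms without copper. For the D–E pair it is shorter than anything in the chosen route.
- *Against it.*
  - A magnesium phenolate flanked by two methoxy groups is a weak aryne nucleophile and competes with the exchange reagent for the aryne.
  - The crowded arylmagnesium can be lost by protonation before it is borylated.
  - A6 then has to grow in both directions. After debenzylation, the D C1 hydroxyl would have to attack ring C at C6, a carbon between an aryloxy and a methoxy group with no activating substituent. That is the least favourable coupling imaginable in this series.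
- *Comparison.* The chosen strategy forms the ring C C6–O–D C1 link from the ring C phenol and a two-carbon unit, so that coupling never arises.

Key step: step 16

Assumption: compounds 1, 3, 6, 11, 17, 18, 22 and 28 are taken as purchasable. Compound 31 and the transient 33 and 35 are racemic, which has no bearing on the achiral target.

## Route

Step 1
Reactants: 1 4-bromo-2,6-dimethoxyphenol
Product: 2 2-(benzyloxy)-5-bromo-1,3-dimethoxybenzene
Conditions: BnBr, K2CO3, DMF, rt
Reagents that add atoms: benzyl bromide, BrCc1ccccc1
Why: Williamson etherification of an acidic, moderately hindered phenol with a reactive benzylic halide. The benzyl group masks the B C4 oxygen so that the bromophenol cannot couple with itself in step 2.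

Step 2
Reactants: 2 2-(benzyloxy)-5-bromo-1,3-dimethoxybenzene; 3 2,4,6-trimethoxyphenol
Product: 4 A–B benzyl ether 2-(benzyloxy)-1,3-dimethoxy-5-(2,4,6-trimethoxyphenoxy)benzene
Conditions: CuI (10 mol %), picolinic acid (20 mol %), K3PO4, DMSO, 100 °C, Ar
Reagents that add atoms: none
Why: Ligand-assisted Ullmann diaryl ether synthesis, in which the picolinate system is suited to di-ortho-substituted phenols. The crowding lies on the electron-rich nucleophile while the bromide carbon of 2 has two ortho hydrogens. Oxygen is excluded because 3 oxidises easily.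

Step 3
Reactants: 4 A–B benzyl ether
Product: 5 A–B phenol 2,6-dimethoxy-4-(2,4,6-trimethoxyphenoxy)phenol
Conditions: H2 (1 atm), 10% Pd/C, EtOAc/MeOH, rt
Reagents that add atoms: none
Why: Hydrogenolysis of a benzyl aryl ether. Methyl and diaryl ethers are untouched and no halogen is left in the molecule.

Step 4
Reactants: 6 5-bromo-1,2,3-trimethoxybenzene
Product: 7 6-bromo-2,3,4-trimethoxybenzaldehyde
Conditions: Cl2CHOMe, TiCl4, CH2Cl2, 0 °C; then aq. HCl
Reagents that add atoms: dichloromethyl methyl ether, COC(Cl)Cl; water, O
Why: Rieche formylation. The two free positions of 6 are equivalent, each ortho to one methoxy group and para to another, so only one aldehyde can form, and the formyl group shuts down a second attack.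

Step 5
Reactants: 5 A–B phenol; 7 6-bromo-2,3,4-trimethoxybenzaldehyde
Product: 8 A–B–C aldehyde 6-[2,6-dimethoxy-4-(2,4,6-trimethoxyphenoxy)phenoxy]-2,3,4-trimethoxybenzaldehyde
Conditions: CuI (10 mol %), picolinic acid (20 mol %), K3PO4, DMSO, 100 °C, Ar
Reagents that add atoms: none
Why: Ullmann diaryl ether synthesis between an electron-rich hindered phenoxide and a bromide that is activated by its ortho formyl group and also has one ortho hydrogen. The aldehyde has no α-hydrogen and tolerates the anhydrous base.

Step 6
Reactants: 8 A–B–C aldehyde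
Product: 10 A–B–C phenol 6-[2,6-dimethoxy-4-(2,4,6-trimethoxyphenoxy)phenoxy]-2,3,4-trimethoxyphenol, via aryl formate 9 (not isolated)
Conditions: mCPBA, CH2Cl2, 0 °C → rt; aq. NaHCO3/Na2S2O3 wash; then K2CO3 (cat.), MeOH, rt
Reagents that add atoms: mCPBA, OOC(=O)c1cccc(Cl)c1
Why: Baeyer–Villiger oxidation. The migrating ring has methoxy ortho and para and aryloxy ortho to the formyl carbon, so aryl migration wins over hydride migration. The formate is removed by transesterification.

Step 7
Reactants: 10 A–B–C phenol; 11 trichloroethylene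
Product: 13 A–B–C (E)-1,2-dichlorovinyl ether (ring C C6–O–CCl=CHCl), via dichloroacetylene 12 (not isolated)
Conditions: K2CO3, DMF, 70 °C
Reagents that add atoms: none
Why: Base eliminates HCl from 11 and the phenoxide adds anti across the small, linear dichloroacetylene, which sets the E geometry. This is the known preparation of aryl dichlorovinyl ethers. The geometry is erased in step 8.

Step 8
Reactants: 13 A–B–C (E)-1,2-dichlorovinyl ether
Product: 16 A–B–C ethynyl ether (ring C C6–O–C≡CH), via chloroethynyl ether 14 (not isolated), via lithium acetylide 15 (not isolated)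
Conditions: n-BuLi (3 equiv), THF, −78 → −40 °C; then H2O, −78 °C
Reagents that add atoms: none
Why: This is the established dichlorovinyl ether route to ynol ethers: vinylic deprotonation with loss of LiCl, chlorine–lithium exchange, then protonation. Any ring lithiation next to a methoxy group is harmless, because the quench only returns hydrogen. The product is purified on base-washed silica and kept cold.

Step 9
Reactants: 17 3,4,5-trimethoxyphenol; 18 4-bromo-3,5-dimethoxybenzaldehyde
Product: 19 G–F aldehyde 3,5-dimethoxy-4-(3,4,5-trimethoxyphenoxy)benzaldehyde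
Conditions: CuI (20 mol %), N,N-dimethylglycine·HCl (40 mol %), Cs2CO3, dioxane, 110 °C, Ar
Reagents that add atoms: none
Why: Ullmann diaryl ether synthesis with matched electronics: an unhindered electron-rich phenoxide and a bromide activated by a para formyl group. The two ortho methoxy groups are small and can coordinate copper.

Step 10
Reactants: 19 G–F aldehyde
Product: 21 G–F phenol 3,5-dimethoxy-4-(3,4,5-trimethoxyphenoxy)phenol, via aryl formate 20 (not isolated)
Conditions: mCPBA, CH2Cl2, 0 °C → rt; aq. NaHCO3/Na2S2O3 wash; then K2CO3 (cat.), MeOH, rt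
Reagents that add atoms: mCPBA, OOC(=O)c1cccc(Cl)c1
Why: Baeyer–Villiger oxidation of a 3,4,5-trioxygenated benzaldehyde, a substrate class known to give the phenol. The para aryloxy oxygen supports aryl migration.

Step 11
Reactants: 21 G–F phenol; 22 2-bromo-3,5-dimethoxybenzaldehyde
Product: 23 E–F–G aldehyde 2-[3,5-dimethoxy-4-(3,4,5-trimethoxyphenoxy)phenoxy]-3,5-dimethoxybenzaldehyde
Conditions: CuI (20 mol %), N,N-dimethylglycine·HCl (40 mol %), Cs2CO3, dioxane, 110 °C, Ar
Reagents that add atoms: none
Why: Ullmann diaryl ether synthesis. The hydroxyl of 21 has two ortho hydrogens, and the bromide of 22 is activated and guided to copper by the ortho formyl group.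

Step 12
Reactants: 23 E–F–G aldehyde
Product: 25 E–F–G phenol 2-[3,5-dimethoxy-4-(3,4,5-trimethoxyphenoxy)phenoxy]-3,5-dimethoxyphenol, via aryl formate 24 (not isolated)
Conditions: mCPBA, CH2Cl2, 0 °C → rt; aq. NaHCO3/Na2S2O3 wash; then K2CO3 (cat.), MeOH, rt
Reagents that add atoms: mCPBA, OOC(=O)c1cccc(Cl)c1
Why: Baeyer–Villiger oxidation of an ortho-aryloxybenzaldehyde, where the ortho oxygen donor supplies the migratory aptitude. Methanolysis of the formate frees the E C1 hydroxyl.

Step 13
Reactants: 25 E–F–G phenol
Product: 26 methyl (E–F–G aryloxy)acetate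
Conditions: BrCH2CO2Me, K2CO3, DMF, rt
Reagents that add atoms: methyl bromoacetate, COC(=O)CBr
Why: Williamson alkylation with an activated primary halide. This forms the future D C4–O bond at an sp3 carbon, where the ortho aryloxy group of ring E matters little.

Step 14
Reactants: 26 methyl (E–F–G aryloxy)acetate
Product: 27 (E–F–G aryloxy)acetic acid
Conditions: LiOH, THF/H2O, rt; then 1 M HCl
Reagents that add atoms: lithium hydroxide, [Li+].[OH-]
Why: Saponification of an unhindered methyl ester. All aryl ethers are inert.

Step 15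
Reactants: 27 (E–F–G aryloxy)acetic acid; 28 ethoxyacetylene
Product: 31 racemic 3-ethoxy-4-(E–F–G aryloxy)cyclobut-2-enone, via acid chloride 29 (not isolated), via aryloxyketene 30 (not isolated)
Conditions: (COCl)2, DMF (cat.), CH2Cl2, 0 °C → rt, evaporate; then 28 (4 equiv), Et3N (slow addition), CH2Cl2, 0 °C → rt
Reagents that add atoms: none
Why: Dehydrochlorination of an aryloxyacetyl chloride is the standard entry to aryloxyketenes. Ketenes add [2+2] to ethoxyacetylene with the alkyne CH carbon bonding to the ketene carbonyl carbon, which places ethoxy at C3 and aryloxy at C4. The C4 stereocenter forms racemic and is erased in step 16, while slow base addition and excess 28 hold back ketene dimerisation.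

Step 16
Reactants: 16 A–B–C ethynyl ether; 31 racemic 3-ethoxy-4-(E–F–G aryloxy)cyclobut-2-enone
Product: 36 protected heptamer (ring D C3–OH and C5–OEt; all other oxygens as methyl ethers), via vinylketene 32 (not isolated), via vinylcyclobutenone 33 (not isolated), via dienylketene 34 (not isolated), via cyclohexadienone 35 (not isolated)
Conditions: 16 (1.3 equiv), PhMe (0.3 M), Ar, sealed tube, 80 °C then 135 °C
Reagents that add atoms: none
Why: This is a Danheiser benzannulation of a cyclobutenone with an ynol ether, here with aryloxy groups on both partners. Heating opens 31 by conrotatory 4π cleavage of its C1–C4 bond, the C4 aryloxy donor lowering the barrier and turning outward, to give vinylketene 32. The CH terminus of 16, the nucleophilic end of the polarised alkyne, attacks the ketene carbonyl carbon and the oxygen-bearing alkyne carbon bonds to the ketene α-carbon, so the [2+2] step should give only 33 and forms D C3–C2 and D C1–C6. The second 4π opening of 33 is reversible, and the isomer 34 with the ketene and the ethoxyvinyl arm cis is drained by 6π disrotatory electrocyclisation between D C4 and D C3, which closes the six-membered ring D as dienone 35. Tautomerisation of 35 to phenol 36 is irreversible and removes the only sp3 centres passed on the way, so the racemic nature of 31 has no consequence and no stereocenter remains. The one selectivity needed is the orientation of the alkyne, and the ynol ether polarity secures it by putting the ring C oxygen para to the ring E oxygen. An aryl ethynyl ether has no β-hydrogen for retro-ene loss to a ketene, so 16 should tolerate the hotter second stage better than an alkyl ynol ether would.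

Step 17
Reactants: 36 protected heptamer
Product: 37 CNP0351377.0 (free heptamer with seventeen hydroxyls)
Conditions: BBr3 (40 equiv), CH2Cl2, −78 °C → rt, Ar; then H2O, 0 °C; Sephadex LH-20 (degassed MeOH)
Reagents that add atoms: none
Why: Lewis-acid cleavage of aryl alkyl ethers, in which bromide attacks the methyl or ethyl carbon of the boron-complexed ether, so the diaryl ether bonds stay intact. The medium stays acidic throughout, which protects the pyrogallol rings from phenolate autoxidation.

## Compound list

1 | 4-bromo-2,6-dimethoxyphenol | COc1cc(Br)cc(OC)c1O | starting material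
2 | 2-(benzyloxy)-5-bromo-1,3-dimethoxybenzene | COc1cc(Br)cc(OC)c1OCc1ccccc1 | intermediate
3 | 2,4,6-trimethoxyphenol | COc1cc(OC)c(O)c(OC)c1 | starting material
4 | A–B benzyl ether, 2-(benzyloxy)-1,3-dimethoxy-5-(2,4,6-trimethoxyphenoxy)benzene | COc1cc(OC)c(Oc2cc(OC)c(OCc3ccccc3)c(OC)c2)c(OC)c1 | intermediate
5 | A–B phenol, 2,6-dimethoxy-4-(2,4,6-trimethoxyphenoxy)phenol | COc1cc(OC)c(Oc2cc(OC)c(O)c(OC)c2)c(OC)c1 | intermediate
6 | 5-bromo-1,2,3-trimethoxybenzene | COc1cc(Br)cc(OC)c1OC | starting material
7 | 6-bromo-2,3,4-trimethoxybenzaldehyde | COc1cc(Br)c(C=O)c(OC)c1OC | intermediate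
8 | A–B–C aldehyde, 6-[2,6-dimethoxy-4-(2,4,6-trimethoxyphenoxy)phenoxy]-2,3,4-trimethoxybenzaldehyde | COc1cc(OC)c(Oc2cc(OC)c(Oc3cc(OC)c(OC)c(OC)c3C=O)c(OC)c2)c(OC)c1 | intermediate
9 | A–B–C aryl formate (ring C C6–OCHO) | COc1cc(OC)c(Oc2cc(OC)c(Oc3cc(OC)c(OC)c(OC)c3OC=O)c(OC)c2)c(OC)c1 | intermediate
10 | A–B–C phenol, 6-[2,6-dimethoxy-4-(2,4,6-trimethoxyphenoxy)phenoxy]-2,3,4-trimethoxyphenol | COc1cc(OC)c(Oc2cc(OC)c(Oc3cc(OC)c(OC)c(OC)c3O)c(OC)c2)c(OC)c1 | intermediate
11 | trichloroethylene | ClC=C(Cl)Cl | starting material
12 | dichloroacetylene | ClC#CCl | intermediate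
13 | A–B–C (E)-1,2-dichlorovinyl ether | COc1cc(OC)c(Oc2cc(OC)c(Oc3cc(OC)c(OC)c(OC)c3O/C(Cl)=C\Cl)c(OC)c2)c(OC)c1 | intermediate
14 | A–B–C chloroethynyl ether | COc1cc(OC)c(Oc2cc(OC)c(Oc3cc(OC)c(OC)c(OC)c3OC#CCl)c(OC)c2)c(OC)c1 | intermediate
15 | A–B–C lithium aryloxyacetylide | COc1cc(OC)c(Oc2cc(OC)c(Oc3cc(OC)c(OC)c(OC)c3OC#C[Li])c(OC)c2)c(OC)c1 | intermediate
16 | A–B–C ethynyl ether | COc1cc(OC)c(Oc2cc(OC)c(Oc3cc(OC)c(OC)c(OC)c3OC#C)c(OC)c2)c(OC)c1 | intermediate
17 | 3,4,5-trimethoxyphenol | COc1cc(O)cc(OC)c1OC | starting material
18 | 4-bromo-3,5-dimethoxybenzaldehyde | COc1cc(C=O)cc(OC)c1Br | starting material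
19 | G–F aldehyde, 3,5-dimethoxy-4-(3,4,5-trimethoxyphenoxy)benzaldehyde | COc1cc(C=O)cc(OC)c1Oc1cc(OC)c(OC)c(OC)c1 | intermediate
20 | G–F aryl formate | COc1cc(OC=O)cc(OC)c1Oc1cc(OC)c(OC)c(OC)c1 | intermediate
21 | G–F phenol, 3,5-dimethoxy-4-(3,4,5-trimethoxyphenoxy)phenol | COc1cc(O)cc(OC)c1Oc1cc(OC)c(OC)c(OC)c1 | intermediate
22 | 2-bromo-3,5-dimethoxybenzaldehyde | COc1cc(C=O)c(Br)c(OC)c1 | starting material
23 | E–F–G aldehyde, 2-[3,5-dimethoxy-4-(3,4,5-trimethoxyphenoxy)phenoxy]-3,5-dimethoxybenzaldehyde | O=Cc1cc(OC)cc(OC)c1Oc1cc(OC)c(Oc2cc(OC)c(OC)c(OC)c2)c(OC)c1 | intermediate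
24 | E–F–G aryl formate | O=COc1cc(OC)cc(OC)c1Oc1cc(OC)c(Oc2cc(OC)c(OC)c(OC)c2)c(OC)c1 | intermediate
25 | E–F–G phenol, 2-[3,5-dimethoxy-4-(3,4,5-trimethoxyphenoxy)phenoxy]-3,5-dimethoxyphenol | Oc1cc(OC)cc(OC)c1Oc1cc(OC)c(Oc2cc(OC)c(OC)c(OC)c2)c(OC)c1 | intermediate
26 | methyl (E–F–G aryloxy)acetate | COC(=O)COc1cc(OC)cc(OC)c1Oc1cc(OC)c(Oc2cc(OC)c(OC)c(OC)c2)c(OC)c1 | intermediate
27 | (E–F–G aryloxy)acetic acid | OC(=O)COc1cc(OC)cc(OC)c1Oc1cc(OC)c(Oc2cc(OC)c(OC)c(OC)c2)c(OC)c1 | intermediate
28 | ethoxyacetylene | CCOC#C | starting material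
29 | (E–F–G aryloxy)acetyl chloride | ClC(=O)COc1cc(OC)cc(OC)c1Oc1cc(OC)c(Oc2cc(OC)c(OC)c(OC)c2)c(OC)c1 | intermediate
30 | (E–F–G aryloxy)ketene | O=C=COc1cc(OC)cc(OC)c1Oc1cc(OC)c(Oc2cc(OC)c(OC)c(OC)c2)c(OC)c1 | intermediate
31 | racemic 3-ethoxy-4-(E–F–G aryloxy)cyclobut-2-enone | CCOC1=CC(=O)C1Oc1cc(OC)cc(OC)c1Oc1cc(OC)c(Oc2cc(OC)c(OC)c(OC)c2)c(OC)c1 | intermediate
32 | vinylketene, 3-ethoxy-4-(E–F–G aryloxy)buta-1,3-dien-1-one, aryloxy trans to the ketene arm | O=C=C/C(OCC)=C/Oc1cc(OC)cc(OC)c1Oc1cc(OC)c(Oc2cc(OC)c(OC)c(OC)c2)c(OC)c1 | intermediate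
33 | racemic 3-(A–B–C aryloxy)-4-[1-ethoxy-2-(E–F–G aryloxy)vinyl]cyclobut-2-enone | COc1cc(OC)c(Oc2cc(OC)c(Oc3cc(OC)c(OC)c(OC)c3OC3=CC(=O)C3/C(OCC)=C/Oc4cc(OC)cc(OC)c4Oc4cc(OC)c(Oc5cc(OC)c(OC)c(OC)c5)c(OC)c4)c(OC)c2)c(OC)c1 | intermediate
34 | dienylketene, 3-(A–B–C aryloxy)-5-ethoxy-6-(E–F–G aryloxy)hexa-1,3,5-trien-1-one, ketene arm and ethoxyvinyl arm cis on the central double bond | COc1cc(OC)c(Oc2cc(OC)c(Oc3cc(OC)c(OC)c(OC)c3O/C(C=C=O)=C/C(OCC)=C/Oc4cc(OC)cc(OC)c4Oc4cc(OC)c(Oc5cc(OC)c(OC)c(OC)c5)c(OC)c4)c(OC)c2)c(OC)c1 | intermediate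
35 | racemic 3-(A–B–C aryloxy)-5-ethoxy-6-(E–F–G aryloxy)cyclohexa-2,4-dienone | COc1cc(OC)c(Oc2cc(OC)c(Oc3cc(OC)c(OC)c(OC)c3OC3=CC(=O)C(Oc4cc(OC)cc(OC)c4Oc4cc(OC)c(Oc5cc(OC)c(OC)c(OC)c5)c(OC)c4)C(OCC)=C3)c(OC)c2)c(OC)c1 | intermediate
36 | protected heptamer, ring D C3–OH and C5–OEt, fifteen methyl ethers | COc1cc(OC)c(Oc2cc(OC)c(Oc3cc(OC)c(OC)c(OC)c3Oc3cc(O)c(Oc4cc(OC)cc(OC)c4Oc4cc(OC)c(Oc5cc(OC)c(OC)c(OC)c5)c(OC)c4)c(OCC)c3)c(OC)c2)c(OC)c1 | intermediate
37 | CNP0351377.0 | Oc1cc(O)c(Oc2cc(O)c(Oc3cc(O)c(O)c(O)c3Oc3cc(O)c(Oc4cc(O)cc(O)c4Oc4cc(O)c(Oc5cc(O)c(O)c(O)c5)c(O)c4)c(O)c3)c(O)c2)c(O)c1 | target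

## Step count and least certain steps

Total step count: 17.

Longest linear sequence: 9 steps (1, 2, 3, 5, 6, 7, 8, 16, 17). The E–F–G branch (9 to 15, then 16 and 17) is equally long, and step 4 is a one-step side branch.

**Step 16 (key step).**
- *Risk.* The bimolecular capture of vinylketene 32 may be too slow. An aryl ynol ether is less nucleophilic than an alkyl one, and both partners are bulky, so three processes can compete:
  - self-reaction of the vinylketene;
  - acylation of the newly formed phenol by the vinylketene;
  - thermal oligomerisation of the terminal alkyne.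
  A stall at the vinylcyclobutenone stage is the second possibility.
- *Fallback.* Ring D is taken from an arene and the chain is grown by the copper chemistry already used. The sequence sets out from 10 and 2 and comes back at 37.
  - Phenol 10 is coupled with 2 under the conditions of step 2 to the tetramer benzyl ether F1, which is hydrogenolysed to the tetramer phenol F2.
  - F2 is coupled, as in step 5, with purchased 2-bromo-4,6-dimethoxybenzaldehyde F3 to the pentamer aldehyde F4.
  - Baeyer–Villiger oxidation and methanolysis of F4 give the pentamer phenol F5.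
  - A second coupling with 2 gives the hexamer benzyl ether F6, and hydrogenolysis gives the hexamer phenol F7.
  - Coupling of F7 with 6 gives the heptadecamethyl ether F8, which is cleaved to 37 as in step 17.
  - This costs eight linear operations and all convergence, but every bond type in it has been exercised earlier in the route.

**Step 15.**
- *Risk.* The aryloxyketene may be lost by dimerisation before it meets the alkyne. The acid chloride may also acylate the activated E C2 position of its own ring. In addition, the vinylogous ester of the product can hydrolyse on silica.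
- *Fallback.* Vinylketene 32 is made without any cyclobutenone. The sequence sets out from 25 and comes back at 32, and thereby at 36.
  - Phenol 25 is alkylated with ethyl 4-chloroacetoacetate (NaH, THF) to ethyl 4-(E–F–G aryloxy)-3-oxobutanoate F9.
  - HC(OEt)3 with catalytic H2SO4 converts F9 into the ethyl (E)-3-ethoxybut-2-enoate F10.
  - LiOH gives the acid F11, and (COCl)2 gives the acid chloride F12.
  - Slow addition of Et3N to F12 in the presence of 16 causes 1,4-dehydrochlorination to 32 at room temperature. Heating then carries the adduct 33 on to 36.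

**Step 8.**
- *Risk.* The terminal ynol ether may be lost on isolation. It can hydrate on acidic surfaces and can oligomerise on concentration or storage.
- *Fallback.* The alkyne is capped. The sequence sets out from 15 and comes back at 36.
  - The acetylide 15 is quenched with Me3SiCl to the trimethylsilylethynyl ether F13, which can be chromatographed and stored.
  - Benzannulation of F13 with 31 should proceed in the same orientation, which the β-silicon effect reinforces. It gives the heptamer silylated at D C2, F14.
  - Ipso-protonation of F14 with CF3CO2H in CH2Cl2 removes the silyl group.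

**Step 9.**
- *Risk.* Copper insertion at a bromide flanked by two methoxy groups may be slow, and reduction of the C–Br bond could then take over.
- *Fallback.* The polarity of the G–F bond is reversed and copper is used oxidatively at room temperature. The sequence sets out from 6 and 1 and comes back at 21, bypassing 19 and 20.
  - Bromine–lithium exchange on 6 followed by B(OMe)3 and acid gives (3,4,5-trimethoxyphenyl)boronic acid F15.
  - Chan–Lam–Evans coupling of F15 with phenol 1 (Cu(OAc)2, pyridine, 4 Å sieves, air, CH2Cl2, rt) gives 5-bromo-1,3-dimethoxy-2-(3,4,5-trimethoxyphenoxy)benzene F16. The aryl bromide is untouched under these conditions.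
  - Bromine–lithium exchange on F16, borylation and H2O2 oxidation give 21.

**Step 17.**
- *Risk.* The sixteen-fold dealkylation may be incomplete because partly cleaved borates precipitate. The free polyphenol may also oxidise in air during chromatography.
- *Fallback.* The product is isolated through a stable derivative. The sequence sets out from 36 and comes back at 37.
  - The crude product of the BBr3 reaction is acetylated directly (Ac2O, pyridine) to the heptadecaacetate F17.
  - F17 is purified on silica, where any partly methylated material is separated.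
  - F17 is then deacetylated by acid-catalysed methanolysis (HCl in degassed MeOH, Ar), so that no phenolate is ever formed.

## Further compounds

F1 | step 16 | tetramer (A–B–C–D) benzyl ether | COc1cc(OC)c(Oc2cc(OC)c(Oc3cc(OC)c(OC)c(OC)c3Oc3cc(OC)c(OCc4ccccc4)c(OC)c3)c(OC)c2)c(OC)c1
F2 | step 16 | tetramer (A–B–C–D) phenol, free hydroxyl at D C4 | COc1cc(OC)c(Oc2cc(OC)c(Oc3cc(OC)c(OC)c(OC)c3Oc3cc(OC)c(O)c(OC)c3)c(OC)c2)c(OC)c1
F3 | step 16 | 2-bromo-4,6-dimethoxybenzaldehyde | COc1cc(Br)c(C=O)c(OC)c1
F4 | step 16 | pentamer (A–E) aldehyde, formyl at E C6 | COc1cc(OC)c(Oc2cc(OC)c(Oc3cc(OC)c(OC)c(OC)c3Oc3cc(OC)c(Oc4cc(OC)cc(OC)c4C=O)c(OC)c3)c(OC)c2)c(OC)c1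
F5 | step 16 | pentamer (A–E) phenol, free hydroxyl at E C6 | COc1cc(OC)c(Oc2cc(OC)c(Oc3cc(OC)c(OC)c(OC)c3Oc3cc(OC)c(Oc4cc(OC)cc(OC)c4O)c(OC)c3)c(OC)c2)c(OC)c1
F6 | step 16 | hexamer (A–F) benzyl ether | COc1cc(OC)c(Oc2cc(OC)c(Oc3cc(OC)c(OC)c(OC)c3Oc3cc(OC)c(Oc4cc(OC)cc(OC)c4Oc4cc(OC)c(OCc5ccccc5)c(OC)c4)c(OC)c3)c(OC)c2)c(OC)c1
F7 | step 16 | hexamer (A–F) phenol, free hydroxyl at F C4 | COc1cc(OC)c(Oc2cc(OC)c(Oc3cc(OC)c(OC)c(OC)c3Oc3cc(OC)c(Oc4cc(OC)cc(OC)c4Oc4cc(OC)c(O)c(OC)c4)c(OC)c3)c(OC)c2)c(OC)c1
F8 | step 16 | heptamer heptadecamethyl ether | COc1cc(OC)c(Oc2cc(OC)c(Oc3cc(OC)c(OC)c(OC)c3Oc3cc(OC)c(Oc4cc(OC)cc(OC)c4Oc4cc(OC)c(Oc5cc(OC)c(OC)c(OC)c5)c(OC)c4)c(OC)c3)c(OC)c2)c(OC)c1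
F9 | step 15 | ethyl 4-(E–F–G aryloxy)-3-oxobutanoate | CCOC(=O)CC(=O)COc1cc(OC)cc(OC)c1Oc1cc(OC)c(Oc2cc(OC)c(OC)c(OC)c2)c(OC)c1
F10 | step 15 | ethyl (E)-3-ethoxy-4-(E–F–G aryloxy)but-2-enoate | CCOC(=O)/C=C(/OCC)COc1cc(OC)cc(OC)c1Oc1cc(OC)c(Oc2cc(OC)c(OC)c(OC)c2)c(OC)c1
F11 | step 15 | (E)-3-ethoxy-4-(E–F–G aryloxy)but-2-enoic acid | OC(=O)/C=C(/OCC)COc1cc(OC)cc(OC)c1Oc1cc(OC)c(Oc2cc(OC)c(OC)c(OC)c2)c(OC)c1
F12 | step 15 | (E)-3-ethoxy-4-(E–F–G aryloxy)but-2-enoyl chloride | ClC(=O)/C=C(/OCC)COc1cc(OC)cc(OC)c1Oc1cc(OC)c(Oc2cc(OC)c(OC)c(OC)c2)c(OC)c1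
F13 | step 8 | A–B–C (trimethylsilyl)ethynyl ether | COc1cc(OC)c(Oc2cc(OC)c(Oc3cc(OC)c(OC)c(OC)c3OC#C[Si](C)(C)C)c(OC)c2)c(OC)c1
F14 | step 8 | protected heptamer with trimethylsilyl at D C2 | COc1cc(OC)c(Oc2cc(OC)c(Oc3cc(OC)c(OC)c(OC)c3Oc3c([Si](C)(C)C)c(O)c(Oc4cc(OC)cc(OC)c4Oc4cc(OC)c(Oc5cc(OC)c(OC)c(OC)c5)c(OC)c4)c(OCC)c3)c(OC)c2)c(OC)c1
F15 | step 9 | (3,4,5-trimethoxyphenyl)boronic acid | COc1cc(B(O)O)cc(OC)c1OC
F16 | step 9 | 5-bromo-1,3-dimethoxy-2-(3,4,5-trimethoxyphenoxy)benzene | COc1cc(Br)cc(OC)c1Oc1cc(OC)c(OC)c(OC)c1
F17 | step 17 | heptamer heptadecaacetate | CC(=O)Oc1cc(OC(C)=O)c(Oc2cc(OC(C)=O)c(Oc3cc(OC(C)=O)c(OC(C)=O)c(OC(C)=O)c3Oc3cc(OC(C)=O)c(Oc4cc(OC(C)=O)cc(OC(C)=O)c4Oc4cc(OC(C)=O)c(Oc5cc(OC(C)=O)c(OC(C)=O)c(OC(C)=O)c5)c(OC(C)=O)c4)c(OC(C)=O)c3)c(OC(C)=O)c2)c(OC(C)=O)c1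
A1 | alternative 1 | cyclopentadienylruthenium hexafluorophosphate complex of the A–B–C trimer benzyl ether, written as its ionic parts | COc1cc(OC)c(Oc2cc(OC)c(Oc3cc(OC)c(OC)c(OC)c3OCc3ccccc3)c(OC)c2)c(OC)c1.[Ru+2].c1cc[cH-]c1.F[P-](F)(F)(F)(F)F
A2 | alternative 1 | cyclopentadienylruthenium hexafluorophosphate complex of 2,5-dichloro-1,3-dimethoxybenzene, written as its ionic parts | COc1cc(Cl)cc(OC)c1Cl.[Ru+2].c1cc[cH-]c1.F[P-](F)(F)(F)(F)F
A3 | alternative 1 | 2-(benzyloxy)-3,4,5-trimethoxyphenol | Oc1cc(OC)c(OC)c(OC)c1OCc1ccccc1
A4 | alternative 2 | 5-[4-(benzyloxy)-2,6-dimethoxyphenoxy]-2,3-dimethoxybenzene-1,4-diol | COc1c(O)cc(Oc2c(OC)cc(OCc3ccccc3)cc2OC)c(O)c1OC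
A5 | alternative 2 | racemic 4-{1-[4-(benzyloxy)-2,6-dimethoxyphenoxy]vinyl}-4-hydroxy-2,3-dimethoxycyclobut-2-enone | COC1=C(OC)C(O)(C(=C)Oc2c(OC)cc(OCc3ccccc3)cc2OC)C1=O
A6 | alternative 3 | 2-[4-(benzyloxy)-2,6-dimethoxyphenoxy]-4,6-dimethoxyphenol | COc1cc(OC)c(O)c(Oc2c(OC)cc(OCc3ccccc3)cc2OC)c1
A7 | alternative 3 | 2-iodo-3,5-dimethoxyphenyl 4-chlorobenzenesulfonate | COc1cc(OC)c(I)c(OS(=O)(=O)c2ccc(Cl)cc2)c1
A8 | alternative 3 | 4-(benzyloxy)-2,6-dimethoxyphenol | COc1cc(OCc2ccccc2)cc(OC)c1O
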